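**Retrosynthetic overview**

1. Locants follow drimane numbering in each half (ring A: C1–C5 and C10; ring B: C5–C10; C11 is the CH2 that links the halves). The target is C2-symmetric, so both halves are built at once on one core (two-directional).
2. Enabling feature: in each half ring B is a cyclohexene whose C8=C9 double bond sits between C7 and C10, a Diels–Alder retron (diene C7=C8–C9=C10, dienophile C5=C6). C2–C3 lies in the middle of the four-atom chain C1–C4 that ties C10 to C5 and closes ring A.
3. Key disconnections: C2=C3 by a Z-selective Wittig reaction between a bis-ylide core and an α-quaternary aldehyde carrying a masked enal; C5–C10 and C6–C7 by an amine-catalysed intramolecular Diels–Alder reaction. Rings A and B of both halves form in that one operation (ring B as the cycloadduct, ring A as the tether ring).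
4. Before it: the C9=C10 geometry comes from directed anti-carbomagnesiation/iodination of but-2-yn-1-ol, C11–C11′ from allylic homocoupling of two molecules of the resulting bromide, then the C1–C2 arms and the phosphonium groups are added at both ends.
5. After it: the activating formyl groups on C6 are removed by decarbonylation and the two C2=C3 double bonds are hydrogenated; the C8=C9 double bonds come from the cycloaddition itself.

Key step: step 10

Remark: the (2S,5S)-imidazolidinone is assumed to expose the same enal face as in its established cycloadditions of (E)-enals, which corresponds to the (5S,10S) series of the target; otherwise its mirror image is used.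

**Route**

Step 1
Reactants: 1 but-2-yn-1-ol; 2 isopropenylmagnesium bromide
Product: 4 (Z)-3-iodo-2-(prop-1-en-2-yl)but-2-en-1-ol, via cyclic alkenylmagnesium alkoxide 3 (not isolated)
Conditions: 2 (3.5 equiv), THF/cyclohexane, reflux; then I2 (4 equiv), THF, −78 → 0 °C
Reagents that add atoms: iodine ([I][I])
Why: Hydroxyl-directed anti-carbomagnesiation of a propargylic alcohol should put the alkenyl group on the carbinol-proximal alkyne carbon and magnesium on the distal one in a five-membered chelate, so iodinolysis with retention gives the tetrasubstituted alkene with iodine cis to CH2OH (the future C9=C10, tether position trans to the isopropenyl group).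

Step 2
Reactants: 4 (Z)-3-iodo-2-(prop-1-en-2-yl)but-2-en-1-ol
Product: 5 (Z)-1-bromo-3-iodo-2-(prop-1-en-2-yl)but-2-ene
Conditions: CBr4, PPh3, CH2Cl2, 0 °C
Reagents that add atoms: carbon tetrabromide (BrC(Br)(Br)Br)
Why: Appel bromination of a primary allylic alcohol is neutral, so the alkenyl iodide, the diene and the alkene geometry should be untouched.

Step 3
Reactants: 5 (Z)-1-bromo-3-iodo-2-(prop-1-en-2-yl)but-2-ene (2 equiv; two molecules are joined)
Product: 6 (2E,6E)-2,7-diiodo-3,6-di(prop-1-en-2-yl)octa-2,6-diene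
Conditions: 5 (2 equiv), Cp2TiCl2 (20 mol %), Mn dust (2 equiv), THF, 23 °C
Reagents that add atoms: second molecule of 5, (Z)-1-bromo-3-iodo-2-(prop-1-en-2-yl)but-2-ene (BrC/C(=C(\I)C)C(C)=C)
Why: Wurtz-type reductive homocoupling of two molecules of the allylic bromide through an allyl-titanium species should join the unhindered CH2 termini (C11–C11′) because the other allylic terminus is fully substituted, and alkenyl iodides are not reduced under these conditions.

Step 4
Reactants: 6 (2E,6E)-2,7-diiodo-3,6-di(prop-1-en-2-yl)octa-2,6-diene; 7 oxirane (2 equiv incorporated, one at each end)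
Product: 9 (3E,7E)-3,8-dimethyl-4,7-di(prop-1-en-2-yl)deca-3,7-diene-1,10-diol, via bis(alkenyllithium) 8 (not isolated)
Conditions: t-BuLi (4.1 equiv), Et2O, −78 °C; then 7 (3 equiv), THF, −78 → 23 °C
Reagents that add atoms: oxirane, second molecule (C1CO1)
Why: Iodine–lithium exchange of alkenyl iodides goes with retention of geometry, and opening of one oxirane by each alkenyllithium terminus puts the two-carbon arm C1–C2 on each C10.

Step 5
Reactants: 9 (3E,7E)-3,8-dimethyl-4,7-di(prop-1-en-2-yl)deca-3,7-diene-1,10-diol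
Product: 10 (3E,7E)-1,10-diiodo-3,8-dimethyl-4,7-di(prop-1-en-2-yl)deca-3,7-diene
Conditions: I2 (2.4 equiv), PPh3 (2.4 equiv), imidazole (5 equiv), CH2Cl2, 0 → 23 °C
Reagents that add atoms: iodine ([I][I])
Why: Appel-type iodination of primary alcohols is reliable and non-acidic, so the dienes should survive.

Step 6
Reactants: 10 (3E,7E)-1,10-diiodo-3,8-dimethyl-4,7-di(prop-1-en-2-yl)deca-3,7-diene
Product: 11 [(3E,7E)-3,8-dimethyl-4,7-di(prop-1-en-2-yl)deca-3,7-diene-1,10-diyl]bis(triphenylphosphonium) diiodide
Conditions: PPh3 (2.5 equiv), MeCN, 80 °C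
Reagents that add atoms: triphenylphosphine (c1ccc(cc1)P(c1ccccc1)c1ccccc1); second molecule of triphenylphosphine (c1ccc(cc1)P(c1ccccc1)c1ccccc1)
Why: SN2 quaternisation of triphenylphosphine by each primary iodide gives a but-3-enyl-type phosphonium salt, a standard precursor of unstabilised ylides.

Step 7
Reactants: 12 3-hydroxy-2,2-dimethylpropanal; 13 (triphenylphosphoranylidene)acetaldehyde
Product: 14 (E)-5-hydroxy-4,4-dimethylpent-2-enal
Conditions: 13 (1.0 equiv), toluene, 80 °C
Reagents that add atoms: none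
Why: Wittig reaction of a stabilised ylide should give the (E)-enal, and the quaternary γ-carbon blocks dienolisation and slows a second homologation.

Step 8
Reactants: 14 (E)-5-hydroxy-4,4-dimethylpent-2-enal
Product: 15 (E)-5,5-dimethoxy-2,2-dimethylpent-3-en-1-ol
Conditions: HC(OMe)3, MeOH, pyridinium p-toluenesulfonate (cat.), 23 °C
Reagents that add atoms: trimethyl orthoformate (COC(OC)OC)
Why: Acid-catalysed acetalisation masks the enal so that only the neopentyl aldehyde made next can meet the ylide; the E geometry keeps the hydroxyl too far away for cyclic acetal formation.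

Step 9
Reactants: 15 (E)-5,5-dimethoxy-2,2-dimethylpent-3-en-1-ol
Product: 16 (E)-5,5-dimethoxy-2,2-dimethylpent-3-enal
Conditions: Dess–Martin periodinane, NaHCO3, CH2Cl2, 0 → 23 °C
Reagents that add atoms: none
Why: Buffered Dess–Martin oxidation of a neopentyl alcohol should give the non-enolisable aldehyde without touching the acid-labile acetal.

Step 10
Reactants: 11 [(3E,7E)-3,8-dimethyl-4,7-di(prop-1-en-2-yl)deca-3,7-diene-1,10-diyl]bis(triphenylphosphonium) diiodide; 16 (E)-5,5-dimethoxy-2,2-dimethylpent-3-enal (2.2 equiv)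
Product: 20 (1S,1′S,4aS,4a′S,8aS,8a′S)-4,4′-(ethane-1,2-diyl)bis(3,4a,8,8-tetramethyl-1,2,4a,5,8,8a-hexahydronaphthalene-1-carbaldehyde), via bis-ylide 17 (not isolated), via hexaene bis(dimethyl acetal) 18 (not isolated), via hexaenedial 19 (not isolated)
Conditions: KN(SiMe3)2 (2.05 equiv), THF, −78 °C; 16 (2.2 equiv), −78 → 0 °C; volatiles (THF, HN(SiMe3)2) removed in vacuo; then, without purification, MeCN/H2O 19:1 (0.01 M), (2S,5S)-5-benzyl-2-tert-butyl-3-methylimidazolidin-4-one·CF3CO2H (40 mol %), 0 → 23 °C
Reagents that add atoms: second molecule of 16, (E)-5,5-dimethoxy-2,2-dimethylpent-3-enal (O=CC(C)(C)/C=C/C(OC)OC); water (O)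
Why: Proposed new method: a salt-free Wittig reaction of the unstabilised bis-ylide with two molecules of the α-quaternary aldehyde should form both C2=C3 bonds with Z geometry, which folds each C1–C4 tether so that C5 lies over C10; acid then unmasks the enals, whose iminium ions with the chiral amine undergo a normal-demand intramolecular Diels–Alder reaction with the electron-rich diene C7=C8–C9=C10, forming C5–C10 and C6–C7 and leaving the new double bond at C8=C9. The closest known reactions are the amine-catalysed intramolecular Diels–Alder reaction of undeca-2,8,10-trienals and one-pot Wittig/intramolecular Diels–Alder sequences; what is not precedented is a diene terminus with two carbon substituents, so that the cycloaddition creates the quaternary C10. Ring B closes as the [4+2] cyclohexene and ring A closes in the same event as the six-membered tether ring (C10–C1–C2=C3–C4–C5), its C2=C3 bond having been made in the Wittig stage. C5, C6 and C10 are set together: the benzyl group of the catalyst blocks one face of the (E)-iminium ion (absolute control), the endo position of the iminium group with the E dienophile gives the trans ring fusion with the formyl group cis to H-5, and C10 follows from the diene geometry fixed in step 1 (methyl inside, tether outside). The step needs Z selectivity in the olefination, endo and facial selectivity in each cycloaddition, and intramolecular over intermolecular reaction; these should be secured by salt-free conditions with a hindered aldehyde, by the catalyst, and by the cis tether with its gem-dimethyl group at high dilution. Because the two cycloadditions are controlled independently, the minor enantiomeric series should end up mainly in the separable meso diastereomer.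

Step 11
Reactants: 20 (1S,1′S,4aS,4a′S,8aS,8a′S)-4,4′-(ethane-1,2-diyl)bis(3,4a,8,8-tetramethyl-1,2,4a,5,8,8a-hexahydronaphthalene-1-carbaldehyde)
Product: 21 1,2-bis[(4aS,8aS)-2,5,5,8a-tetramethyl-3,4,4a,5,8,8a-hexahydronaphthalen-1-yl]ethane
Conditions: RhCl(PPh3)3 (2.2 equiv), toluene, 110 °C
Reagents that add atoms: none
Why: Tsuji–Wilkinson decarbonylation (oxidative addition into the formyl C–H bond, CO extrusion, reductive elimination) should remove the activating carbon from each C6 and erase that stereocentre, while the tetrasubstituted and the hindered cis-disubstituted alkenes are poor partners for hydroacylation.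

Step 12
Reactants: 21 1,2-bis[(4aS,8aS)-2,5,5,8a-tetramethyl-3,4,4a,5,8,8a-hexahydronaphthalen-1-yl]ethane
Product: 22 1,2-bis[(4aS,8aS)-2,5,5,8a-tetramethyl-3,4,4a,5,6,7,8,8a-octahydronaphthalen-1-yl]ethane (target)
Conditions: H2 (1 atm), Pd/C (5 % palladium on carbon), EtOAc, 23 °C
Reagents that add atoms: none
Why: Heterogeneous hydrogenation should saturate the two cis-disubstituted C2=C3 double bonds while the tetrasubstituted C8=C9 double bonds stay inert under these mild conditions; no stereocentre is formed.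

**Compound list**

1 | but-2-yn-1-ol | CC#CCO | starting material
2 | isopropenylmagnesium bromide | CC(=C)[Mg]Br | starting material
3 | 3-methyl-4-(prop-1-en-2-yl)-2,5-dihydro-1,2-oxamagnesole (cyclic alkenylmagnesium alkoxide) | C=C(C)C1=C(C)[Mg]OC1 | intermediate
4 | (Z)-3-iodo-2-(prop-1-en-2-yl)but-2-en-1-ol | OC/C(=C(\I)C)C(C)=C | intermediate
5 | (Z)-1-bromo-3-iodo-2-(prop-1-en-2-yl)but-2-ene | BrC/C(=C(\I)C)C(C)=C | intermediate
6 | (2E,6E)-2,7-diiodo-3,6-di(prop-1-en-2-yl)octa-2,6-diene | C(/C(=C(\I)C)C(C)=C)C/C(=C(\I)C)C(C)=C | intermediate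
7 | oxirane | C1CO1 | starting material
8 | 2,7-dilithio analogue of 6, alkene geometry retained (bis(alkenyllithium)) | C(/C(=C(\[Li])C)C(C)=C)C/C(=C(\[Li])C)C(C)=C | intermediate
9 | (3E,7E)-3,8-dimethyl-4,7-di(prop-1-en-2-yl)deca-3,7-diene-1,10-diol | C(/C(=C(\CCO)C)C(C)=C)C/C(=C(\CCO)C)C(C)=C | intermediate
10 | (3E,7E)-1,10-diiodo-3,8-dimethyl-4,7-di(prop-1-en-2-yl)deca-3,7-diene | C(/C(=C(\CCI)C)C(C)=C)C/C(=C(\CCI)C)C(C)=C | intermediate
11 | [(3E,7E)-3,8-dimethyl-4,7-di(prop-1-en-2-yl)deca-3,7-diene-1,10-diyl]bis(triphenylphosphonium) diiodide | C(/C(=C(\CC[P+](c1ccccc1)(c1ccccc1)c1ccccc1)C)C(C)=C)C/C(=C(\CC[P+](c1ccccc1)(c1ccccc1)c1ccccc1)C)C(C)=C.[I-].[I-] | intermediate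
12 | 3-hydroxy-2,2-dimethylpropanal | OCC(C)(C)C=O | starting material
13 | (triphenylphosphoranylidene)acetaldehyde | O=CC=P(c1ccccc1)(c1ccccc1)c1ccccc1 | starting material
14 | (E)-5-hydroxy-4,4-dimethylpent-2-enal | OCC(C)(C)/C=C/C=O | intermediate
15 | (E)-5,5-dimethoxy-2,2-dimethylpent-3-en-1-ol | OCC(C)(C)/C=C/C(OC)OC | intermediate
16 | (E)-5,5-dimethoxy-2,2-dimethylpent-3-enal | O=CC(C)(C)/C=C/C(OC)OC | intermediate
17 | bis-ylide of 11: (3E,7E)-3,8-dimethyl-4,7-di(prop-1-en-2-yl)deca-3,7-diene-1,10-diylidenebis(triphenylphosphorane) | C(/C(=C(\CC=P(c1ccccc1)(c1ccccc1)c1ccccc1)C)C(C)=C)C/C(=C(\CC=P(c1ccccc1)(c1ccccc1)c1ccccc1)C)C(C)=C | intermediate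
18 | (2E,5Z,8E,12E,15Z,18E)-1,1,20,20-tetramethoxy-4,4,8,13,17,17-hexamethyl-9,12-di(prop-1-en-2-yl)icosa-2,5,8,12,15,18-hexaene | C(/C(=C(\C/C=C\C(C)(C)/C=C/C(OC)OC)C)C(C)=C)C/C(=C(\C/C=C\C(C)(C)/C=C/C(OC)OC)C)C(C)=C | intermediate
19 | (2E,5Z,8E,12E,15Z,18E)-4,4,8,13,17,17-hexamethyl-9,12-di(prop-1-en-2-yl)icosa-2,5,8,12,15,18-hexaenedial | C(/C(=C(\C/C=C\C(C)(C)/C=C/C=O)C)C(C)=C)C/C(=C(\C/C=C\C(C)(C)/C=C/C=O)C)C(C)=C | intermediate
20 | (1S,1′S,4aS,4a′S,8aS,8a′S)-4,4′-(ethane-1,2-diyl)bis(3,4a,8,8-tetramethyl-1,2,4a,5,8,8a-hexahydronaphthalene-1-carbaldehyde); drimane locants: 5S,6S,10S in each half, trans-fused, formyl on C6 cis to H-5 | C(C1=C(C)C[C@H](C=O)[C@H]2C(C)(C)C=CC[C@]12C)CC1=C(C)C[C@H](C=O)[C@H]2C(C)(C)C=CC[C@]12C | intermediate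
21 | 1,2-bis[(4aS,8aS)-2,5,5,8a-tetramethyl-3,4,4a,5,8,8a-hexahydronaphthalen-1-yl]ethane | C(C1=C(C)CC[C@H]2C(C)(C)C=CC[C@]12C)CC1=C(C)CC[C@H]2C(C)(C)C=CC[C@]12C | intermediate
22 | 1,2-bis[(4aS,8aS)-2,5,5,8a-tetramethyl-3,4,4a,5,6,7,8,8a-octahydronaphthalen-1-yl]ethane | CC1=C(CCC2=C(C)CC[C@H]3C(C)(C)CCC[C@]23C)[C@@]2(C)CCCC(C)(C)[C@@H]2CC1 | target

**Totals**

Total step count: 12. Longest linear sequence: 9 steps (steps 1–6, then 10–12).

**Steps most likely to fail**

Step 10 (Proposed new method). The doubly substituted diene terminus may be too hindered for the iminium dienophile at a temperature where the catalyst still controls the face. The acid stage may also isomerise or oligomerise the electron-rich dienes, so that conversion stalls at 19 or facial and endo selectivity erode. Incomplete Z selectivity in the olefination would leave arms that cannot cyclise.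

The fallback separates the two bond formations and uses an auxiliary with Lewis-acid activation, all known reaction types. It sets out from 12 and 11 and returns at 20. Horner–Wadsworth–Emmons reaction of 12 with (S)-4-benzyl-3-[(diethoxyphosphoryl)acetyl]oxazolidin-2-one (LiCl, i-Pr2NEt, MeCN) would give (S)-4-benzyl-3-[(E)-5-hydroxy-4,4-dimethylpent-2-enoyl]oxazolidin-2-one F1 (auxiliary enantiomer to be matched to the required face, written as S). Dess–Martin oxidation would give (S)-4-benzyl-3-[(E)-4,4-dimethyl-5-oxopent-2-enoyl]oxazolidin-2-one F2. Wittig reaction of F2 (2.2 equiv) with the bis-ylide from 11 (KN(SiMe3)2, THF, −78 °C) would give the isolated hexaene bis-imide F3. Its double intramolecular Diels–Alder reaction under Me2AlCl (CH2Cl2, −30 °C), the chelation-activated auxiliary-controlled variant known for triene N-acyloxazolidinones, should give the bis-imide cycloadduct F4. LiBH4 (THF/MeOH) would release the auxiliary and give the bis(hydroxymethyl) compound F5, and Dess–Martin oxidation of F5 leads back to 20.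

Step 11. CO extrusion at the hindered secondary acyl-rhodium centres may be slow, so β-hydride elimination, alkene isomerisation or hydroacylation of the nearby double bonds could compete, and the double decarbonylation may stop halfway.

The fallback replaces metal-mediated decarbonylation by radical decarboxylation. It sets out from 20 and returns at 21. Pinnick oxidation of 20 (NaClO2, NaH2PO4, 2-methylbut-2-ene, t-BuOH/H2O) would give the dicarboxylic acid F6. Activation with oxalyl chloride and sodium 2-thioxopyridin-1(2H)-olate would give the bis(2-thioxopyridin-1(2H)-yl) ester F7, used without isolation. Irradiation of F7 with t-BuSH (Barton decarboxylation) should give 21.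

Step 1. The alkenyl Grignard reagent may add slowly or with incomplete regio- and anti-selectivity, and iodinolysis of the chelate may be incomplete, so the tetrasubstituted alkene would form as a mixture of isomers.

The fallback builds the same alkene by syn-carbocupration of an ynoate and cross-coupling. It sets out from 7 and returns at 9. Opening of 7 with lithiated ethyl propiolate (n-BuLi, BF3·OEt2, THF, −78 °C) would give ethyl 5-hydroxypent-2-ynoate F8, and silylation (TBSCl, imidazole) its silyl ether F9. Addition of Me2CuLi (THF, −78 °C) followed by iodine would give ethyl (E)-5-[(tert-butyldimethylsilyl)oxy]-2-iodo-3-methylpent-2-enoate F10. Suzuki–Miyaura coupling with isopropenylboronic acid pinacol ester (PdCl2(dppf), K3PO4) would give ethyl (Z)-5-[(tert-butyldimethylsilyl)oxy]-3-methyl-2-(prop-1-en-2-yl)pent-2-enoate F11. Reduction with i-Bu2AlH would give the allylic alcohol F12, Appel bromination the allylic bromide F13, and homocoupling of two molecules of F13 (Cp2TiCl2 cat., Mn) the bis(silyl ether) F14. Bu4NF then gives 9.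

Further compounds
F1 | step 10 | (S)-4-benzyl-3-[(E)-5-hydroxy-4,4-dimethylpent-2-enoyl]oxazolidin-2-one | OCC(C)(C)/C=C/C(=O)N1[C@@H](Cc2ccccc2)COC1=O
F2 | step 10 | (S)-4-benzyl-3-[(E)-4,4-dimethyl-5-oxopent-2-enoyl]oxazolidin-2-one | O=CC(C)(C)/C=C/C(=O)N1[C@@H](Cc2ccccc2)COC1=O
F3 | step 10 | 3,3′-[(2E,5Z,8E,12E,15Z,18E)-4,4,8,13,17,17-hexamethyl-9,12-di(prop-1-en-2-yl)icosa-2,5,8,12,15,18-hexaenedioyl]bis[(S)-4-benzyloxazolidin-2-one] (hexaene bis-imide) | C(/C(=C(\C/C=C\C(C)(C)/C=C/C(=O)N1[C@@H](Cc2ccccc2)COC1=O)C)C(C)=C)C/C(=C(\C/C=C\C(C)(C)/C=C/C(=O)N1[C@@H](Cc2ccccc2)COC1=O)C)C(C)=C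
F4 | step 10 | bis-imide cycloadduct: analogue of 20 with each formyl group replaced by [(S)-4-benzyl-2-oxooxazolidin-3-yl]carbonyl, ring configuration as in 20 | C(C1=C(C)C[C@H](C(=O)N3[C@@H](Cc4ccccc4)COC3=O)[C@H]2C(C)(C)C=CC[C@]12C)CC1=C(C)C[C@H](C(=O)N3[C@@H](Cc4ccccc4)COC3=O)[C@H]2C(C)(C)C=CC[C@]12C
F5 | step 10 | bis(hydroxymethyl) analogue of 20 (CH2OH on C6 and C6′, configuration as in 20) | C(C1=C(C)C[C@H](CO)[C@H]2C(C)(C)C=CC[C@]12C)CC1=C(C)C[C@H](CO)[C@H]2C(C)(C)C=CC[C@]12C
F6 | step 11 | dicarboxylic acid analogue of 20 (CO2H on C6 and C6′, configuration as in 20) | C(C1=C(C)C[C@H](C(=O)O)[C@H]2C(C)(C)C=CC[C@]12C)CC1=C(C)C[C@H](C(=O)O)[C@H]2C(C)(C)C=CC[C@]12C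
F7 | step 11 | bis(2-thioxopyridin-1(2H)-yl) ester of F6 | C(C1=C(C)C[C@H](C(=O)ON3C=CC=CC3=S)[C@H]2C(C)(C)C=CC[C@]12C)CC1=C(C)C[C@H](C(=O)ON3C=CC=CC3=S)[C@H]2C(C)(C)C=CC[C@]12C
F8 | step 1 | ethyl 5-hydroxypent-2-ynoate | CCOC(=O)C#CCCO
F9 | step 1 | ethyl 5-[(tert-butyldimethylsilyl)oxy]pent-2-ynoate | CCOC(=O)C#CCCO[Si](C)(C)C(C)(C)C
F10 | step 1 | ethyl (E)-5-[(tert-butyldimethylsilyl)oxy]-2-iodo-3-methylpent-2-enoate | CCOC(=O)/C(I)=C(C)\CCO[Si](C)(C)C(C)(C)C
F11 | step 1 | ethyl (Z)-5-[(tert-butyldimethylsilyl)oxy]-3-methyl-2-(prop-1-en-2-yl)pent-2-enoate | CCOC(=O)/C(C(C)=C)=C(C)\CCO[Si](C)(C)C(C)(C)C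
F12 | step 1 | (Z)-5-[(tert-butyldimethylsilyl)oxy]-3-methyl-2-(prop-1-en-2-yl)pent-2-en-1-ol | OC/C(C(C)=C)=C(C)\CCO[Si](C)(C)C(C)(C)C
F13 | step 1 | (Z)-[5-bromo-3-methyl-4-(prop-1-en-2-yl)pent-3-en-1-yl]oxy(tert-butyl)dimethylsilane | BrC/C(C(C)=C)=C(C)\CCO[Si](C)(C)C(C)(C)C
F14 | step 1 | bis(tert-butyldimethylsilyl) ether of 9 | C(/C(=C(\CCO[Si](C)(C)C(C)(C)C)C)C(C)=C)C/C(=C(\CCO[Si](C)(C)C(C)(C)C)C)C(C)=C
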